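By 12 min the new flask has had its last portion for 6.00 min, and your hunch that its percentages will sit with the ash and maple runs looks sound to us. We therefore spend our thought on the dissolved gas, which no run measured.

| flask | substrate | gas phase | remark | time |
|---|---|---|---|---|
| ash | 0.25 M (in portions, 2) | 52 mM (held) | run made earlier; portions every 6.0 min |  |
| maple | 1 M (in portions, 2) | 52 mM (held) | run made earlier; portions every 6.0 min |  |
| flask | 0.50 M (in portions, 2) | 52 mM (held) | the portions of substrate follow each other after 6.0 min, the first at the start | 12 min |

| run | time / min | isomer of the product / % | target / % |
|---|---|---|---|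
| ash | 1.00 | 0 | 48 |
| ash | 2.00 | 5 | 49 |
| ash | 3.00 | 3 | 44 |
| ash | 6.00 | 11 | 41 |
| ash | 12.0 | 25 | 72 |
| maple | 1.00 | 1 | 48 |
| maple | 2.00 | 0 | 48 |
| maple | 3.00 | 8 | 43 |
| maple | 6.00 | 11 | 38 |
| maple | 12.0 | 26 | 75 |

(scatter of a reading: 2 percentage points)

- the numbers in the tables scatter by 2 percentage points (one standard deviation)
- at the start none of the gas phase is in solution
- a reading or a percentage of target counts all its forms, free or not

- the isomer of the product in the flask at 12 min, as a percentage of the substrate charged
- the target in the flask at 12 min, as a percentage of the substrate charged
- concentration of dissolved gas at 12 min, in M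

We count turnovers of the dissolved-gas pool. In the maple run the reading at 1.00 min shows 0.480 M of target, which is 9.23 times what the pool holds at saturation. That ratio, gas drawn through the pool divided by the saturation concentration, we call the refill count, a turnover number of the pool. In the maple run, then, the pool was filled once in every 0.108 min on average over that first stretch, as far as this scattered reading tells. Each portion in the new flask asks for a refill count of 4.81, less than the maple run managed, and the wait before the reading is far longer than one filling. In both runs target reads lower at 6.00 min than at 1.00 min, so we take it that the substrate of a portion has stopped drawing on the pool well before the next step of the run, and our own reckoning puts the dissolved gas in the new flask at 52 mM.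

The forecast gives isomer 25.5%, target 73.5% and dissolved gas 0.02 M, calling the gas “probably near saturation or lower”. We take its first two figures, but its gas figure is lower than ours.

    target ⇌ isomer of the product (K = 6.30, k = 6.70 × 10⁻⁴ s⁻¹)
    dissolved gas ⇌ dormant form (K = 5.00, k = 0.00360 s⁻¹)
    substrate + dissolved gas → target (k = 3.50 M⁻¹ s⁻¹)
    gas phase ⇌ dissolved gas, rate k4*(csat - [dissolved gas]) (kL = 0.540 s⁻¹)
    substrate + target ⇌ idle adduct, settled at all times (K = 1.80 M⁻¹)

The flask gives isomer 28.3%, target 71.7% and dissolved gas 0.0518 M. At 12.0 min the flask also holds dormant form at 0.102 M, a refill count of 1.96 on top of the 9.62 that the whole charge of substrate asked for. The neighbour flask, held the same but read at 30.0 min, has dormant form at 0.187 M, a refill count of 3.60, with its dissolved gas at 0.0519 M.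

The readings come from a simulation on assumed constants.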